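At early times this flask holds Jb, Jc and the first portion of Ja, but no Je. Once Je appears, each new Ja can react with Jb or with Je.

    Ja + Je → Jh (k1 = 11.0 M⁻¹ s⁻¹)
    Je → Jj (k2 = 0.0102 s⁻¹)
    Jk ⇌ Je, rate k3*(cs3 - [Je]) while solid is left; crystals form when [Je] > cs3 (cs3 = 8.3 mM, k3 = 11.4 s⁻¹)
    Jd + Jc ⇌ Jg (K4 = 78000 M⁻¹, k4 = 67.9 M⁻¹ s⁻¹)
    Jb + Jd ⇌ Jf, settled at all times (K5 = 2.3 × 10⁵ M⁻¹)
    Ja + Jb → Jd + Je (k6 = 97.3 M⁻¹ s⁻¹)

Ja 10 mM (in portions, 2); Jb 30.0 mM; Jc 12.0 mM; time 25 min; the portions of Ja follow each other after 1.0 s, the first at the start

- at 25 min, what has stopped the reaction, if anything has (forward and back rates have come level / it is still moving / Jc has run out first / all of Ja has reacted / Jb has run out first)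
- part of the Ja gone at 25 min
- the Jj standing at 25 min, as a percentage of the Ja charged

- in percentages every species weighs as the Ja in it: one Jh counts as two
- for Je the Jk is counted in
- as a solid, counted per litre of solution: Jk
- the reaction counts as stopped when no species that holds the Ja changes by six tenths of a point or more over the second half of the time
- run time (flask): 25 min

Two chemists dispute that choice. Both take the symmetric case, Ja used equally fast on the two routes, as the zero of their scale. Both use the selectivity factor, the rate constant of Ja with Jb over that of Ja with Je, 8.85. Let x be the Je made so far, so [Je] is about x.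

The rival says Jc catches every Jd, so each Ja costs one Jb. Level then falls at 27.0 mM of x.

I say Jd lands on Jb, because the balance constant times the charge is larger for Jb, at 6900, than for Jc, at 940. Each Ja then costs two Jb, and [Jb] is the charge less two times x. My level point, the Je made at which the two routes of Ja run equally fast, is 14.2 mM.

Both points lie above the Ja charge of 10 mM, so we agree that Jb wins. We differ on the size of the leak. Summing [Je]/(sel [Jb]) over x gives 0.366 mM of Jh for me and 0.245 mM for the rival.

Each Jh eats one Ja and one Je. Je has a lifetime of 98.0 s, much shorter than the run, so what survives becomes Jj. Even on the 10.0 mM of Jb left at the end of the charge, Ja lives about 1.03 s. I therefore expect Ja to run out, with 100% gone and 92.7% of Jj. The rival expects 95.1% of Jj.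

The forecast stands on my side, “each Ja uses two Jb”, and says all of Ja has reacted, 100% gone and 93.5% of Jj, a little above my figure.

The flask gives all of Ja has reacted, 100% gone and 93.6% of Jj, nearer my figure than the rival's. At 25.0 min the flask holds more Jf, 7.86 mM, than Jg, 1.82 mM. At 0.0171 min Ja in this flask goes 39 times faster by Jb than by Je, well above level, and its charge stays under 14.2 mM. In the neighbour flask with 12 mM of Jb, the level point is 5.68 mM, below the same Ja charge, and Jh stands at 56.7% against 43.3% of Jj. The rival's Jc gets its due in the end state of that neighbour flask, which holds more Jg, 4.19 mM, than Jf, 2.97 mM.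

The constants used here belong to no real substance; the run is a simulation.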